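I followed one fraction through each flask.

    substrate ⇌ intermediate (K1 = 0.073, k1 = 0.39 /h)
    first nucleophile + intermediate → target (k2 = 1.1 × 10⁵ /M/h)
    second nucleophile + intermediate → other capture product (k3 = 2000 /M/h)
    gas ⇌ first nucleophile, rate k4*(csat - [first nucleophile]) (k4 = 2.9 /h, csat = 3.3 mM)
    2 first nucleophile → homo dimer (k5 = 67 /M/h)

all flasks: gas 3.3 mM (held); time 20 h
- ash: substrate 0.020 M (fed, over 15 h); second nucleophile 0.0600 M; all else is in the flask from the start; the feed brings no volume worth counting
- alder: substrate 0.020 M; second nucleophile 0.0600 M (fed, over 15 h); all else is in the flask from the start; the feed brings no volume worth counting
- cedar: substrate 0.020 M; second nucleophile 0.0600 M; everything together at the start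

- a step written with two of one species runs at k times the square of its concentration and takes two of it each time
- at the start none of first nucleophile is dissolved
- run time (ash): 20 h

- the flask with the highest amount of target, in percent of the substrate charged ("all alike" if they lie within 1.5 percentage points) (ash / alder / cedar / all alike)
- final target, as a percentage of the substrate charged, in ash
- final target, as a percentage of the substrate charged, in alder
- final target, as a percentage of the substrate charged, in cedar

In the first instants of cedar, no first nucleophile was dissolved, and the intermediate met the second nucleophile at its whole charge. That capture ran at 120 /h, far faster than reversion at 5.34 /h. So I let the substrate drain by the forward step, with a half-life of 1.78 h. I reckoned the selectivity as a capture share: the rate of capture by the first nucleophile over the sum of both capture rates, with a selectivity factor of 55.0.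

In alder, the substrate's mean life by the forward step was 2.56 h, and by then the feed had brought 17.1% of the second nucleophile's charge. With the first nucleophile at saturation, that gives 94.7%, the capture share at saturation.

Then I iterated through the middle of the run. I took a capture demand of 3.90 mM/h, the forward step on half the charge of substrate, and set it with the homo dimer's 1.46 mM/h draw against a transfer of at most 9.57 mM/h. Putting the share back, my first round put alder's dissolved first nucleophile at 46.2% of saturation. A second round raised it to 60.4%, and alder's share came to 91.4%.

Cedar, with the whole charge of second nucleophile, had a capture share at saturation of 75.2%. My rounds put its dissolved first nucleophile at 54.1% of saturation, then 70.2%, which gives 68.0%.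

I took ash's demand equal to its feed, 1.33 mM/h, so its rounds gave 74.3% and 81.9% of saturation. I let ash's substrate decay by the forward step after the feed stopped, which left 2.43% of the charge in my reckoning, so I put ash at 69.5%. My ranking put alder first.

The forecast gave 71% in ash, 92% in alder and 64% in cedar, with alder ahead, holding that in alder “the substrate burns off early”.

The run gave 70.2% in ash, 92.3% in alder and 64.8% in cedar, so alder led. Alder's other capture product stood at 7.69%, more than the 5.30% that the capture share at saturation leaves. In alder's neighbour with 0.034 M of substrate, the same 94.7% met a demand of 6.63 mM/h. The first round gave 19.2% of saturation, and the second closed at a share of 89.0%. That flask ended at 88.9%.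

All constants are made up, and the outcome is calculated.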